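**Assumption:** (S)-5-(hydroxymethyl)furan-2(5H)-one, but-2-yn-1-ol and the simple reagents are purchasable. The Kishi ligand enantiomer and the (–)-Ipc2B(methallyl) reagent are the ones that give 5S and 8S, and the C2 epimer of ketal 15 with C1 trans to C6 is recycled.

## Retrosynthetic overview
1. The target comes from esterification of the C8-OH with methacrylic anhydride, after desilylation and α-methylenation of the saturated trans-lactone 16. The bridged 10-membered ring 16 comes from the **proposed new Z-selective RCM** of the 2-vinyl-2-methoxy-2,5-dihydrofuran 15 bearing a C10 isopropenyl group.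
2. Ketal 15 comes from MeOH closure of the Z-γ-hydroxy-enone 14. Enone 14 comes from MnO2 oxidation of the bis-allylic alcohol in the Ni/Cr-coupling adduct 13. Adduct 13 comes from asymmetric Nozaki–Hiyama–Kishi coupling of lactone aldehyde 12 with Z-vinyl iodide 4, which forms C4–C5 and sets C5.
3. Lactone aldehyde 12 comes from (S)-5-hydroxymethylbutenolide: C6 is from the starting material, C7 from trans cuprate addition, and C8 from Brown methallylation.
4. Ring-formation order: γ-lactone (pre-formed) → dihydrofuran ketal → oxa-bridged 10-membered carbocycle (RCM closes C1=C10) → α-methylene.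

## Route

**Step 1**
Reactants: 1 but-2-yn-1-ol
Product: 2 (2Z)-3-iodobut-2-en-1-ol
Conditions: Red-Al, THF, 0 °C→rt; EtOAc, –78 °C; I2, –78→0 °C
Reagents that add atoms: iodine, II
Why: Red-Al trans-hydroalumination of the propargylic alkoxide puts Al at C3, and I2 iodinolysis with retention gives the Z-vinyl iodide (I cis to CH2OH).

**Step 2**
Reactants: 2
Product: 3 (2Z)-3-iodobut-2-enal
Conditions: MnO2 (10 equiv), CH2Cl2, rt; used crude
Reagents that add atoms: none
Why: Allylic alcohol oxidation with MnO2 leaves the C=C geometry intact.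

**Step 3**
Reactants: 3
Product: 4 (4Z)-5-iodohexa-1,4-dien-3-ol (racemic at C3)
Conditions: CH2=CHMgBr, THF, –78 °C
Reagents that add atoms: vinylmagnesium bromide, C=C[Mg]Br
Why: 1,2-Grignard addition to the enal; the new carbinol centre becomes C2 and is destroyed by oxidation in Step 12, so racemic 4 is acceptable.

**Step 4**
Reactants: 5 (S)-5-(hydroxymethyl)furan-2(5H)-one
Product: 6 (S)-5-[(triethylsilyloxy)methyl]furan-2(5H)-one
Conditions: TESCl, imidazole, DMF, 0 °C
Reagents that add atoms: chlorotriethylsilane, CC[Si](Cl)(CC)CC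
Why: Silyl protection of the primary alcohol; the C6 stereocentre comes from the chiral-pool starting material.

**Step 5**
Reactants: 6
Product: 7 (4R,5S)-5-[(triethylsilyloxy)methyl]-4-vinyloxolan-2-one
Conditions: CH2=CHMgBr, CuBr·SMe2, TMSCl, THF, –78 °C; then aq NH4Cl
Reagents that add atoms: vinylmagnesium bromide, C=C[Mg]Br
Why: Cu-mediated 1,4-addition (conjugate addition) occurs anti to the C5 side chain, giving the trans-lactone and setting C7 (R).

**Step 6**
Reactants: 7
Product: 8 (2S,3S)-2-[(triethylsilyloxy)methyl]-5-oxooxolane-3-carbaldehyde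
Conditions: OsO4 (cat.), NaIO4, 2,6-lutidine, dioxane/H2O, rt; used crude
Reagents that add atoms: sodium periodate as O-atom source, [Na+].[O-]I(=O)(=O)=O
Why: Lemieux–Johnson cleavage of the vinyl group under buffered, non-basic conditions avoids C7 epimerisation and β-elimination.

**Step 7**
Reactants: 8
Product: 9 (4R,5S)-4-[(1S)-1-hydroxy-3-methylbut-3-en-1-yl]-5-[(triethylsilyloxy)methyl]oxolan-2-one
Conditions: (–)-Ipc2B(methallyl) (from (+)-α-pinene), Et2O, –78 °C; then NaBO3·4H2O, THF/H2O
Reagents that add atoms: B-methallyldiisopinocampheylborane, C=C(C)CB(C1CC2CC(C2(C)C)C1C)C1CC2CC(C2(C)C)C1C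
Why: Brown asymmetric allylboration is reagent-controlled (Si-face attack), setting C8 (S) and installing C9–C10; the perborate work-up spares the lactone.

**Step 8**
Reactants: 9
Product: 10 (4S,5S)-4-[(1S)-1-(TBSO)-3-methylbut-3-en-1-yl]-5-[(triethylsilyloxy)methyl]oxolan-2-one
Conditions: TBSOTf, 2,6-lutidine, CH2Cl2, –78→0 °C
Reagents that add atoms: tert-butyldimethylsilyl triflate, C[Si](C)(C(C)(C)C)OS(=O)(=O)C(F)(F)F
Why: Silylation of the secondary alcohol; no stereocentre is touched.

**Step 9**
Reactants: 10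
Product: 11 (4S,5S)-4-[(1S)-1-(TBSO)-3-methylbut-3-en-1-yl]-5-(hydroxymethyl)oxolan-2-one
Conditions: PPTS (0.2 equiv), MeOH, 0 °C→rt
Reagents that add atoms: none
Why: The primary TES ether is cleaved selectively in the presence of the secondary TBS ether and the lactone.

**Step 10**
Reactants: 11
Product: 12 (2S,3S)-3-[(1S)-1-(TBSO)-3-methylbut-3-en-1-yl]-5-oxooxolane-2-carbaldehyde
Conditions: Dess–Martin periodinane, NaHCO3, CH2Cl2, 0 °C; filtered through silica and used at once
Reagents that add atoms: none
Why: Mild, buffered alcohol oxidation keeps the α-acyloxy aldehyde C6 stereocentre intact.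

**Step 11**
Reactants: 12 + 4 (2.5 equiv)
Product: 13 (4S,5S)-4-[(1S)-1-(TBSO)-3-methylbut-3-en-1-yl]-5-[(1S,2Z)-1,4-dihydroxy-2-methylhexa-2,5-dien-1-yl]oxolan-2-one (C4′ epimer mixture)
Conditions: CrCl2, cat. NiCl2, chiral sulfonamide ligand (S)-L*, Et3N, MeCN, rt
Reagents that add atoms: none
Why: Ni/Cr Nozaki–Hiyama–Kishi vinylation retains the Z-alkene, and the chiral sulfonamide–Cr complex (reagent control) overrides the substrate's Felkin bias to set C5 (S); the C2 carbinol epimers are irrelevant because C2 is oxidised next.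

**Step 12**
Reactants: 13
Product: 14 (4S,5S)-4-[(1S)-1-(TBSO)-3-methylbut-3-en-1-yl]-5-[(1S,2Z)-1-hydroxy-2-methyl-4-oxohexa-2,5-dien-1-yl]oxolan-2-one (in equilibrium with the 2-hydroxy-2-vinyl-2,5-dihydrofuran hemiketal)
Conditions: MnO2 (20 equiv), CH2Cl2, 0 °C→rt
Reagents that add atoms: none
Why: MnO2 allylic oxidation is chemoselective for the doubly allylic C2 alcohol over the hindered, inductively deactivated C5 alcohol; the Z-γ-hydroxy-enone then closes to the hemiketal, so the C2 stereocentre disappears.

**Step 13**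
Reactants: 14
Product: 15 (4S,5S)-4-[(1S)-1-(TBSO)-3-methylbut-3-en-1-yl]-5-[(2S,5S)-5-ethenyl-5-methoxy-3-methyl-2,5-dihydrofuran-2-yl]oxolan-2-one
Conditions: MeOH/HC(OMe)3, PPTS (0.1 equiv), 0 °C
Reagents that add atoms: methanol, CO
Why: Acid-catalysed hemiketal→methyl ketal conversion via an oxocarbenium ion; the C2 epimers equilibrate, the isomer with C1 cis to C6 (2S, able to bridge) is separated, and the other is recycled under the same conditions.

**Step 14**
Reactants: 15
Product: 16 TBS ether of 8-desmethacryloyl-11,13-dihydro-2-deethoxy-2β-methoxyphantomolin (bridged ketal, 1(10)Z)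
Conditions: Mo-MAP alkylidene catalyst (10 mol %), C6H6 (1 mM), 22 °C, 10 Torr
Reagents that add atoms: none (ethylene is lost)
Why: Proposed new method: Z-selective ring-closing metathesis forms the trisubstituted C1=C10 alkene across a bicyclo[6.2.1] oxa-bridged 10-membered ring. The Mo=CH2 or Mo=CHR species adds to the α,α-dialkoxyallyl vinyl group C1=CH2, and a syn-configured metallacyclobutane with the bulky aryloxide closes onto the C10 isopropenyl group. The bridging ring makes the C2–C9 cis arrangement (Z) the only accessible geometry, and ethylene removal drives the reaction. The closest known reactions are Mo-MAP Z-selective macrocyclic RCM and Ru-catalysed RCM to trisubstituted cycloalkenes, but this oxygen-bridged, hindered substrate has not been tried.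

**Step 15**
Reactants: 16
Product: 17 TBS ether of 8-desmethacryloyl-2-deethoxy-2β-methoxyphantomolin
Conditions: LiHMDS, THF, –78 °C; Me2N=CH2+ I–; then MeI, CH2Cl2; then DBU
Reagents that add atoms: Eschenmoser's salt, C=[N+](C)C.[I-] (supplies the =CH2 carbon)
Why: α-Methylenation via the lactone enolate (Mannich aminomethylation, then Hofmann-type elimination); C6 and C7 are not acidic and are not epimerised.

**Step 16**
Reactants: 17
Product: 18 8-desmethacryloyl-2-deethoxy-2β-methoxyphantomolin (free C8 alcohol)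
Conditions: HF·pyridine, pyridine/THF, 0 °C→rt
Reagents that add atoms: none
Why: Buffered fluoride desilylation avoids alkoxide formation, which could translactonise to the 8,12-olide, and avoids strong acid that could open the ketal.

**Step 17**
Reactants: 18
Product: 19 2-deethoxy-2β-methoxyphantomolin (target)
Conditions: methacrylic anhydride, DMAP, Et3N, BHT (cat.), CH2Cl2, 0 °C→rt
Reagents that add atoms: methacrylic anhydride, C=C(C)C(=O)OC(=O)C(C)=C
Why: Acylation of the C8 secondary alcohol with retention of configuration; no stereocentre is touched.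

## Compound list
1 | but-2-yn-1-ol | CC#CCO | starting material
2 | (2Z)-3-iodobut-2-en-1-ol | C/C(I)=C/CO | intermediate
3 | (2Z)-3-iodobut-2-enal | C/C(I)=C/C=O | intermediate
4 | (4Z)-5-iodohexa-1,4-dien-3-ol (racemic at C3) | C=CC(O)/C=C(/C)I | intermediate
5 | (S)-5-(hydroxymethyl)furan-2(5H)-one | OC[C@H]1OC(=O)C=C1 | starting material
6 | (S)-5-(TES-oxymethyl)furan-2(5H)-one | CC[Si](CC)(CC)OC[C@H]1OC(=O)C=C1 | intermediate
7 | (4R,5S)-5-(TES-oxymethyl)-4-vinyloxolan-2-one | CC[Si](CC)(CC)OC[C@H]1OC(=O)C[C@@H]1C=C | intermediate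
8 | (2S,3S)-2-(TES-oxymethyl)-5-oxooxolane-3-carbaldehyde | CC[Si](CC)(CC)OC[C@H]1OC(=O)C[C@@H]1C=O | intermediate
9 | (4R,5S)-4-[(1S)-1-hydroxy-3-methylbut-3-enyl]-5-(TES-oxymethyl)oxolan-2-one | CC[Si](CC)(CC)OC[C@H]1OC(=O)C[C@@H]1[C@@H](O)CC(C)=C | intermediate
10 | TBS ether of 9 | CC[Si](CC)(CC)OC[C@H]1OC(=O)C[C@@H]1[C@@H](O[Si](C)(C)C(C)(C)C)CC(C)=C | intermediate
11 | primary alcohol from 10 | OC[C@H]1OC(=O)C[C@@H]1[C@@H](O[Si](C)(C)C(C)(C)C)CC(C)=C | intermediate
12 | lactone aldehyde | O=C[C@H]1OC(=O)C[C@@H]1[C@@H](O[Si](C)(C)C(C)(C)C)CC(C)=C | intermediate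
13 | NHK diol (5S; C2 epimeric) | C=CC(O)/C=C(/C)[C@H](O)[C@H]1OC(=O)C[C@@H]1[C@@H](O[Si](C)(C)C(C)(C)C)CC(C)=C | intermediate
14 | Z-γ-hydroxy-enone | C=CC(=O)/C=C(/C)[C@H](O)[C@H]1OC(=O)C[C@@H]1[C@@H](O[Si](C)(C)C(C)(C)C)CC(C)=C | intermediate
15 | 2-vinyl-2-methoxy-2,5-dihydrofuran ketal | C=C[C@@]1(OC)C=C(C)[C@H](O1)[C@H]2OC(=O)C[C@@H]2[C@@H](O[Si](C)(C)C(C)(C)C)CC(C)=C | intermediate
16 | RCM product (11,13-dihydro, 8-OTBS) | CC(C)(C)[Si](C)(C)O[C@H]1C/C(C)=C\[C@@]2(OC)C=C(C)[C@H](O2)[C@H]2OC(=O)C[C@@H]21 | intermediate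
17 | α-methylene lactone, 8-OTBS | CC(C)(C)[Si](C)(C)O[C@H]1C/C(C)=C\[C@@]2(OC)C=C(C)[C@H](O2)[C@H]2OC(=O)C(=C)[C@@H]21 | intermediate
18 | C8 alcohol | O[C@H]1C/C(C)=C\[C@@]2(OC)C=C(C)[C@H](O2)[C@H]2OC(=O)C(=C)[C@@H]21 | intermediate
19 | 2-deethoxy-2β-methoxyphantomolin | C=C(C)C(=O)O[C@H]1C/C(C)=C\[C@@]2(OC)C=C(C)[C@H](O2)[C@H]2OC(=O)C(=C)[C@@H]21 | target

**Total steps:** 17. **Longest linear sequence:** 14 steps (5 → 19); the vinyl iodide branch is 3 steps and joins at Step 11.

## Three steps most likely to fail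
1. **Step 14 (proposed new RCM).** Risks are poor conversion of the hindered tertiary vinyl ketal with the 1,1-disubstituted olefin, or oligomerisation. Fallback: reverse the ring-forming order. Run conventional Ru (Hoveyda–Grubbs II) RCM on the open-chain diol 13 to form the carbocycle, separate the Z-isomer, then close the oxa-bridge by MnO2 oxidation and MeOH/PPTS ketalisation (Steps 12–13 chemistry).
2. **Step 11 (C5 stereocontrol in the NHK).** The catalyst may not override the Felkin-anti bias of the α-acyloxy aldehyde. Fallback: use the C2-OTES analogue of 4 in an achiral NHK and take the Felkin-anti (5R) adduct. Invert C5 by Mitsunobu reaction with chloroacetic acid, then cleave the chloroacetate with thiourea. This is a stepwise substrate-control plus inversion route.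
3. **Step 12 (regioselective MnO2 oxidation / stability of the divinyl ketone).** MnO2 may oxidise C5 or over-react. Fallback: with the C2-OTES vinyl iodide, protect C5-OH as its chloroacetate, remove the TES group (PPTS, MeOH), oxidise C2-OH with Dess–Martin periodinane, then cleave the chloroacetate with thiourea to give 14. This uses an orthogonal protecting-group sequence.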